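(The data were computed on assumed constants.)

The flask is slow, so we ask which concentration its rate follows.

| flask | substrate | reagent | free catalyst | second catalyst | remark | time |
|---|---|---|---|---|---|---|
| south-west | 1.4 M | 0.60 equiv | 0.1 mol% | 0.2 mol% | run made earlier |  |
| north-west | 1.4 M | 1.2 equiv | 0.1 mol% | 0.2 mol% | run made earlier |  |
| autumn | 1.4 M | 1.10 equiv | 0.1 mol% | 0.2 mol% |  | 2.0 d |
| summer | 1.4 M | 1.30 equiv | 0.1 mol% | 0.2 mol% |  | 2.0 d |
| winter | 1.4 M | 1.60 equiv | 0.1 mol% | 0.2 mol% |  | 2.0 d |

| run | time / h | substrate / % | isomer of the product / % | target / % | open intermediate / % |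
|---|---|---|---|---|---|
| south-west | 2.50 | 83.5 | 0.7 | 1.0 | 15.2 |
| south-west | 4.00 | 75.4 | 1.2 | 1.6 | 21.9 |
| south-west | 6.00 | 64.7 | 0.8 | 3.7 | 30.3 |
| south-west | 10.0 | 49.3 | 1.6 | 6.6 | 41.5 |
| south-west | 15.0 | 35.2 | 4.1 | 10.6 | 50.7 |
| south-west | 20.0 | 24.4 | 4.4 | 13.7 | 55.5 |
| south-west | 30.0 | 12.3 | 7.4 | 20.7 | 59.3 |
| north-west | 5.00 | 69.4 | 1.6 | 4.6 | 23.5 |
| north-west | 10.0 | 49.3 | 3.7 | 12.5 | 34.1 |
| north-west | 15.0 | 34.8 | 7.1 | 19.9 | 38.7 |
| north-west | 20.0 | 24.7 | 9.3 | 26.7 | 38.7 |
| north-west | 25.0 | 16.6 | 12.4 | 31.7 | 38.7 |
| north-west | 30.0 | 11.6 | 13.8 | 37.8 | 35.8 |

(each reading ± 0.5 percentage points)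

- what was read earlier has a scatter of 0.5 percentage points, one standard deviation

* which of these there is most of at the end, counted by the substrate in it, autumn (target / open intermediate / substrate / isomer of the product)
* which of these there is most of at the end, counted by the substrate in it, summer (target / open intermediate / substrate / isomer of the product)
* which of these there is most of at the end, counted by the substrate in it, winter (target / open intermediate / substrate / isomer of the product)
* the largest of these amounts at the end, in percent of the substrate charged, autumn
* the largest of these amounts at the end, in percent of the substrate charged, summer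
* the largest of these amounts at the end, in percent of the substrate charged, winter

Opening comes first. Both earlier runs hold 49.3% of the substrate at 10.0 h, though the north-west run has twice the reagent. So the fraction left halves about every 10.0 h at either reagent level, and after 2.0 d we expect 3.35%.

Product comes next. We count target plus isomer of the product, each costing one reagent. In the north-west run the open intermediate reads 38.7% at 15.0 h and 38.7% at 25.0 h, yet product formation slows as reagent goes. With the intermediate this steady, still 35.8% at 30.0 h, the rate reads as following reagent, which is a pseudo-first-order decay. We call its constant the reagent constant, the fall in the logarithm of the fraction of reagent left per hour: 0.0205 h⁻¹. In the first 5.00 h of that run, with less intermediate present, it reads 0.0106 h⁻¹. At 30.0 h of the north-west run, target reads a share 0.733 of the product.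

These give a bracket. For the top we keep the plateau constant throughout, supposing the intermediate stays near or below its plateau. For the foot we keep the early constant, supposing it stays near its early level. Target is then share times equivalents times the reagent fraction used. On these suppositions, which are estimates and not firm bounds, autumn lies between 32.2% and 50.4%, and summer between 38.0% and 59.6%. Winter starts from 46.8%, and its top is tightened by the substrate opened, to 70.8%, less than the reagent reckoning gives. At the foot, autumn's open intermediate reckons to 52.7%, more than target. At the top it reckons to 27.8%, less than target. The north-west run holds more intermediate at 15.0 h than at 5.00 h, so we commit to the top's order for autumn, with target leading, and to the same order for summer and winter, whose tops stand higher.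

The forecast, resting on “saturation of the second catalyst”, says target at 49% in autumn, 55% in summer and 61% in winter, each inside our bracket.

The flasks give target at 48.5% in autumn, target at 54.6% in summer and target at 61.3% in winter.

    target + free catalyst ⇌ isomer of the product + free catalyst, rate k1*[free catalyst]*[target] forward; the back reaction follows from the equilibrium constant (K = 0.390, k = 0.0500 L mol⁻¹ s⁻¹)
    second catalyst + open intermediate ⇌ catalyst intermediate (K = 2.90 L mol⁻¹, k = 0.150 L mol⁻¹ s⁻¹)
    reagent + catalyst intermediate → second catalyst + target (k = 0.00350 L mol⁻¹ s⁻¹)
    substrate + free catalyst → free catalyst + open intermediate (k = 0.0140 L mol⁻¹ s⁻¹)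

The reagent constant predicts 37.4% of the reagent left at 2.0 d. Autumn holds 39% and winter 47%, when its open intermediate is down to 11.7%. Now leave winter until 8.0 d. The constant would take up 1.57 equivalents, more than the substrate can use, so substrate is the limiting reagent and target should reach the share, 73.3%. That flask gives 71.9% target, with 0% of the substrate and 38% of the reagent left.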